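**Retrosynthetic overview**

1. The target is the head-to-tail hydroarylation dimer of one chromene monomer (5-hydroxy-7-(4-hydroxyphenethyl)-8-prenyl-2,2-dimethyl-2H-chromene). The C4–C6' bond and the only stereocentre are made last, by a chiral-acid-catalysed dimerisation that turns one chromene into the 4-aryl chroman.
2. The monomer comes from its 6-carbomethoxy derivative. The ester is a traceless control group: it hydrogen-bonds the 5-OH so the pyran closes on the other oxygen, blocks C6 so an O-prenyl group travels to C8 by para-Claisen–Cope shift, acidifies the 7-methyl for C-benzylation to the bibenzyl, and finally leaves as CO2.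
3. The chromene ester comes from two molecules of methyl acetoacetate plus prenal. The benzene ring (tetraketide aldol aromatisation) and the 2H-pyran ring (Knoevenagel/oxa-6π) are both closed in one flask.
4. Ring order: benzene ring, then pyran ring (same operation). The chroman ring of the target is the second monomer's pyran ring, saturated in the dimerisation. The two hydroxyphenyl rings come from 4-methoxybenzyl chloride.

The sense of induction in step 6 is not assigned in advance; it must be determined on the first run, and the acid is then used as whichever enantiomer delivers the (4R) dimer.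

**Route**

Step 1
Reactants: 1 methyl acetoacetate (two molecules); 2 prenal (3-methylbut-2-enal)
Product: 6 methyl 5-hydroxy-2,2,7-trimethyl-2H-chromene-6-carboxylate, via methyl 3,5,7-trioxooctanoate 3 (not isolated), via methyl orsellinate 4 (not isolated), via Knoevenagel o-quinone methide 5 (not isolated)
Conditions: NaH, THF, 0 °C; n-BuLi, −78 °C → reflux; AcOH; then 2, ethylenediammonium diacetate (20 mol%), PhMe, 110 °C (THF distilled out)
Reagents that add atoms: none
Why: Claisen self-condensation of the acetoacetate dianion gives tetraketide 3, which closes the benzene ring by intramolecular aldol condensation/aromatisation (biomimetic orsellinate synthesis), and in the same flask 4 undergoes Knoevenagel condensation with 2 at C3 followed by oxa-6π electrocyclisation of 5 onto the para oxygen only, because the ortho-OH stays hydrogen-bonded to the ester; no stereocentre is formed.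

Step 2
Reactants: 6 methyl 5-hydroxy-2,2,7-trimethyl-2H-chromene-6-carboxylate; 7 prenyl bromide (1-bromo-3-methylbut-2-ene)
Product: 8 methyl 2,2,7-trimethyl-5-[(3-methylbut-2-en-1-yl)oxy]-2H-chromene-6-carboxylate
Conditions: K2CO3, DMF, 50 °C
Reagents that add atoms: none
Why: Williamson ether synthesis on the only free (ester-chelated) phenol, the other oxygen being already tied up in the pyran ring, so O-alkylation is unambiguous.

Step 3
Reactants: 8 methyl 2,2,7-trimethyl-5-[(3-methylbut-2-en-1-yl)oxy]-2H-chromene-6-carboxylate; 9 4-methoxybenzyl chloride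
Product: 11 methyl 7-[2-(4-methoxyphenyl)ethyl]-2,2-dimethyl-5-[(3-methylbut-2-en-1-yl)oxy]-2H-chromene-6-carboxylate, via benzylic lithium species 10 (not isolated)
Conditions: LiN(iPr)2 (1.2 equiv), THF, −78 °C; then 9, −78 → 0 °C
Reagents that add atoms: none
Why: Lateral (benzylic) lithiation of an ortho-toluate, in which the ester acidifies the 7-methyl group and carbanion 10 is C-alkylated by the benzylic chloride (SN2), builds the bibenzyl CH2–CH2 link without any hydrogenation that would touch the alkenes.

Step 4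
Reactants: 11 methyl 7-[2-(4-methoxyphenyl)ethyl]-2,2-dimethyl-5-[(3-methylbut-2-en-1-yl)oxy]-2H-chromene-6-carboxylate
Product: 14 methyl 5-hydroxy-7-[2-(4-methoxyphenyl)ethyl]-2,2-dimethyl-8-(3-methylbut-2-en-1-yl)-2H-chromene-6-carboxylate, via ortho-dienone 12 (not isolated), via para-dienone 13 (not isolated)
Conditions: PhNEt2, 195 °C, sealed tube, 3 h
Reagents that add atoms: none
Why: Aromatic para-Claisen rearrangement (Claisen then Cope, two [3,3] shifts): both ortho positions of the ether are quaternary (ester-bearing C6 and C4a), so dienone 12 cannot enolise and passes the allyl unit on to C8, the only free ring carbon, the double inversion delivering an unrearranged prenyl group as known for ortho-carbomethoxy aryl allyl ethers.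

Step 5
Reactants: 14 methyl 5-hydroxy-7-[2-(4-methoxyphenyl)ethyl]-2,2-dimethyl-8-(3-methylbut-2-en-1-yl)-2H-chromene-6-carboxylate
Product: 16 7-[2-(4-hydroxyphenyl)ethyl]-2,2-dimethyl-8-(3-methylbut-2-en-1-yl)-2H-chromen-5-ol, via carboxylic acid 15 (not isolated)
Conditions: NaSEt (6 equiv), DMF, 140 °C; cold 1 M HCl work-up; crude 15, PhMe, 110 °C
Reagents that add atoms: none
Why: Thiolate SN2 O-demethylation cleaves both the hindered methyl ester and the aryl methyl ether, and the resulting 2-hydroxy-4-alkoxybenzoic acid 15 loses CO2 on warming (thermal protodecarboxylation of a β-resorcylic-type acid, as in cannabinoid acids), the alkenes being inert to the soft nucleophile.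

Step 6
Reactants: 16 7-[2-(4-hydroxyphenyl)ethyl]-2,2-dimethyl-8-(3-methylbut-2-en-1-yl)-2H-chromen-5-ol (two molecules, one as electrophile and one as nucleophile)
Product: 18 (4R)-4-{5-hydroxy-7-[2-(4-hydroxyphenyl)ethyl]-2,2-dimethyl-8-(3-methylbut-2-en-1-yl)-2H-chromen-6-yl}-7-[2-(4-hydroxyphenyl)ethyl]-2,2-dimethyl-8-(3-methylbut-2-en-1-yl)-3,4-dihydro-2H-chromen-5-ol, via chromenone o-quinone methide 17 (not isolated)
Conditions: 3,3'-bis(2,4,6-triisopropylphenyl)-1,1'-binaphthyl-2,2'-diyl N-(trifluoromethanesulfonyl)phosphoramide (5 mol%, enantiomer chosen for the (4R) dimer), PhMe, 5 Å MS, −20 °C, 0.05 M, stopped near 60% conversion (16 recovered and recycled)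
Reagents that add atoms: none
Why: Proposed new method: the strong chiral acid protonates the electron-rich chromene of one molecule of 16 at C3 and, with loss of the 5-OH proton, gives o-quinone methide 17 hydrogen-bonded to the chiral anion, while a second molecule of 16, held through its own 5-OH by the same catalyst, adds through C6 (ortho to OH, para to the ring oxygen) to C4 in a face-selective 1,4-addition that sets the (4R) centre and re-aromatises the chroman ring; the closest known reaction types are chiral-phosphoric-acid-catalysed conjugate additions of phenols and naphthols to in situ o-quinone methides, Markovnikov hydroarylation of 2-vinylphenols, and the achiral acid dimerisation of 2,2-dimethylchromenes.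

**Compound list**

1 | methyl acetoacetate (methyl 3-oxobutanoate) | CC(=O)CC(=O)OC | starting material
2 | prenal (3-methylbut-2-enal) | CC(C)=CC=O | starting material
3 | methyl 3,5,7-trioxooctanoate (tetraketide, present as its polyanion, not isolated) | CC(=O)CC(=O)CC(=O)CC(=O)OC | intermediate
4 | methyl orsellinate (methyl 2,4-dihydroxy-6-methylbenzoate, not isolated) | COC(=O)c1c(C)cc(O)cc1O | intermediate
5 | Knoevenagel o-quinone methide: methyl 2-hydroxy-6-methyl-3-(3-methylbut-2-en-1-ylidene)-4-oxocyclohexa-1,5-diene-1-carboxylate (not isolated) | COC(=O)C1=C(O)C(=CC=C(C)C)C(=O)C=C1C | intermediate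
6 | methyl 5-hydroxy-2,2,7-trimethyl-2H-chromene-6-carboxylate | COC(=O)c1c(C)cc2OC(C)(C)C=Cc2c1O | intermediate
7 | prenyl bromide (1-bromo-3-methylbut-2-ene) | CC(C)=CCBr | starting material
8 | methyl 2,2,7-trimethyl-5-[(3-methylbut-2-en-1-yl)oxy]-2H-chromene-6-carboxylate | COC(=O)c1c(C)cc2OC(C)(C)C=Cc2c1OCC=C(C)C | intermediate
9 | 4-methoxybenzyl chloride | COc1ccc(CCl)cc1 | starting material
10 | benzylic lithium species of 8 (lithiated at the 7-methyl group, not isolated) | COC(=O)c1c(C[Li])cc2OC(C)(C)C=Cc2c1OCC=C(C)C | intermediate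
11 | methyl 7-[2-(4-methoxyphenyl)ethyl]-2,2-dimethyl-5-[(3-methylbut-2-en-1-yl)oxy]-2H-chromene-6-carboxylate | COC(=O)c1c(CCc3ccc(OC)cc3)cc2OC(C)(C)C=Cc2c1OCC=C(C)C | intermediate
12 | ortho-dienone: methyl 7-[2-(4-methoxyphenyl)ethyl]-2,2-dimethyl-6-(2-methylbut-3-en-2-yl)-5-oxo-5,6-dihydro-2H-chromene-6-carboxylate (racemic, not isolated) | COC(=O)C1(C(C)(C)C=C)C(=O)C2=C(OC(C)(C)C=C2)C=C1CCc1ccc(OC)cc1 | intermediate
13 | para-dienone: methyl 7-[2-(4-methoxyphenyl)ethyl]-2,2-dimethyl-8-(3-methylbut-2-en-1-yl)-5-oxo-5,8-dihydro-2H-chromene-6-carboxylate (racemic, not isolated) | COC(=O)C1=C(CCc2ccc(OC)cc2)C(CC=C(C)C)C2=C(C=CC(C)(C)O2)C1=O | intermediate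
14 | methyl 5-hydroxy-7-[2-(4-methoxyphenyl)ethyl]-2,2-dimethyl-8-(3-methylbut-2-en-1-yl)-2H-chromene-6-carboxylate | COC(=O)c1c(CCc3ccc(OC)cc3)c(CC=C(C)C)c2OC(C)(C)C=Cc2c1O | intermediate
15 | 5-hydroxy-7-[2-(4-hydroxyphenyl)ethyl]-2,2-dimethyl-8-(3-methylbut-2-en-1-yl)-2H-chromene-6-carboxylic acid (not isolated) | OC(=O)c1c(CCc3ccc(O)cc3)c(CC=C(C)C)c2OC(C)(C)C=Cc2c1O | intermediate
16 | 7-[2-(4-hydroxyphenyl)ethyl]-2,2-dimethyl-8-(3-methylbut-2-en-1-yl)-2H-chromen-5-ol (monomer) | CC(C)=CCc1c(CCc2ccc(O)cc2)cc(O)c2C=CC(C)(C)Oc12 | intermediate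
17 | chromenone o-quinone methide, tautomer of 16: 7-[2-(4-hydroxyphenyl)ethyl]-2,2-dimethyl-8-(3-methylbut-2-en-1-yl)-2,3-dihydro-5H-chromen-5-one with a C4=C4a double bond (not isolated) | CC(C)=CCC1=C2OC(C)(C)CC=C2C(=O)C=C1CCc1ccc(O)cc1 | intermediate
18 | (4R)-4-{5-hydroxy-7-[2-(4-hydroxyphenyl)ethyl]-2,2-dimethyl-8-(3-methylbut-2-en-1-yl)-2H-chromen-6-yl}-7-[2-(4-hydroxyphenyl)ethyl]-2,2-dimethyl-8-(3-methylbut-2-en-1-yl)-3,4-dihydro-2H-chromen-5-ol | CC(C)=CCc1c(CCc2ccc(O)cc2)c([C@H]2CC(C)(C)Oc3c(CC=C(C)C)c(CCc4ccc(O)cc4)cc(O)c32)c(O)c2c1OC(C)(C)C=C2 | target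

**Step count**

Total step count: 6.
Longest linear sequence: 6 steps (1 → 6 → 8 → 11 → 14 → 16 → 18); 2, 7 and 9 are bought reagents.

**The three steps most likely to fail**

The dimerisation (step 6) is the least secure. It is a new asymmetric reaction and may give low ee. The cation may be trapped by the chromene or prenyl alkene instead of C6. It may also over-react, because 18 still carries a free C6'–H and a chromene. The fallback sets out from 16 and comes back at 18, giving up catalyst control. Compound 16 is dimerised with an achiral acid (diphenyl hydrogen phosphate, (PhO)2P(O)OH, 10 mol%, PhMe, 0 °C, partial conversion) to the racemic dimer rac-4-{5-hydroxy-7-[2-(4-hydroxyphenyl)ethyl]-2,2-dimethyl-8-(3-methylbut-2-en-1-yl)-2H-chromen-6-yl}-7-[2-(4-hydroxyphenyl)ethyl]-2,2-dimethyl-8-(3-methylbut-2-en-1-yl)-3,4-dihydro-2H-chromen-5-ol F7. The enantiomers are separated by preparative chromatography on a chiral stationary phase (amylose tris(3,5-dimethylphenylcarbamate), CO2/MeOH). The (4R) enantiomer is 18, assigned by ECD and X-ray analysis of a heavy-atom ester; the (4S) enantiomer is discarded.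

The one-flask double ring closure (step 1) is the second risk. The self-condensation is only moderate in yield, and its by-products (open keto esters, pyranones) also consume prenal in the second stage. The fallback sets out from 2 and comes back at 6, reversing the ring order (pyran first, benzene second). Prenal 2 is condensed with bought 4-hydroxy-6-methyl-2H-pyran-2-one (ethylenediammonium diacetate, EtOAc, 80 °C) to 2,2,7-trimethyl-2H,5H-pyrano[4,3-b]pyran-5-one F1. The lithium enolate of methyl acetate (LiN(iPr)2, THF, −78 °C → rt) opens the lactone to methyl 3-[2,2-dimethyl-6-(2-oxopropyl)-2H-pyran-5-yl]-3-oxopropanoate F2 (not isolated). F2 closes by aldol condensation and dehydration (AcOH, 60 °C) to 6.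

The double demethylation–decarboxylation (step 5) is the third risk. Thiolate at 140 °C may not cleave the anisole cleanly in the presence of the chromene and the phenoxide. The fallback sets out from 8 and comes back at 15, changing the phenol protecting group so that no O-demethylation is needed. Lithium species 10 (from 8, as in step 3) is alkylated with bought tert-butyl[4-(bromomethyl)phenoxy]dimethylsilane to methyl 7-{2-[4-(tert-butyldimethylsilyloxy)phenyl]ethyl}-2,2-dimethyl-5-[(3-methylbut-2-en-1-yl)oxy]-2H-chromene-6-carboxylate F3. Heating as in step 4 takes F3 through the silyl-protected ortho-dienone F4 and the silyl-protected para-dienone F5 (neither isolated) to methyl 7-{2-[4-(tert-butyldimethylsilyloxy)phenyl]ethyl}-5-hydroxy-2,2-dimethyl-8-(3-methylbut-2-en-1-yl)-2H-chromene-6-carboxylate F6. KOH in EtOH–H2O at reflux, then cold 1 M HCl, cleaves silyl ether and ester together to acid 15, which is decarboxylated to 16 as before.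

**Further compounds**

F1 | step 1 | 2,2,7-trimethyl-2H,5H-pyrano[4,3-b]pyran-5-one | CC1=CC2=C(C=CC(C)(C)O2)C(=O)O1
F2 | step 1 | methyl 3-[2,2-dimethyl-6-(2-oxopropyl)-2H-pyran-5-yl]-3-oxopropanoate | COC(=O)CC(=O)C1=C(CC(C)=O)OC(C)(C)C=C1
F3 | step 5 | methyl 7-{2-[4-(tert-butyldimethylsilyloxy)phenyl]ethyl}-2,2-dimethyl-5-[(3-methylbut-2-en-1-yl)oxy]-2H-chromene-6-carboxylate | COC(=O)c1c(CCc3ccc(O[Si](C)(C)C(C)(C)C)cc3)cc2OC(C)(C)C=Cc2c1OCC=C(C)C
F4 | step 5 | silyl-protected ortho-dienone: methyl 7-{2-[4-(tert-butyldimethylsilyloxy)phenyl]ethyl}-2,2-dimethyl-6-(2-methylbut-3-en-2-yl)-5-oxo-5,6-dihydro-2H-chromene-6-carboxylate (racemic) | COC(=O)C1(C(C)(C)C=C)C(=O)C2=C(OC(C)(C)C=C2)C=C1CCc1ccc(O[Si](C)(C)C(C)(C)C)cc1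
F5 | step 5 | silyl-protected para-dienone: methyl 7-{2-[4-(tert-butyldimethylsilyloxy)phenyl]ethyl}-2,2-dimethyl-8-(3-methylbut-2-en-1-yl)-5-oxo-5,8-dihydro-2H-chromene-6-carboxylate (racemic) | COC(=O)C1=C(CCc2ccc(O[Si](C)(C)C(C)(C)C)cc2)C(CC=C(C)C)C2=C(C=CC(C)(C)O2)C1=O
F6 | step 5 | methyl 7-{2-[4-(tert-butyldimethylsilyloxy)phenyl]ethyl}-5-hydroxy-2,2-dimethyl-8-(3-methylbut-2-en-1-yl)-2H-chromene-6-carboxylate | COC(=O)c1c(CCc3ccc(O[Si](C)(C)C(C)(C)C)cc3)c(CC=C(C)C)c2OC(C)(C)C=Cc2c1O
F7 | step 6 | racemic dimer (both C4 configurations of 18) | CC(C)=CCc1c(CCc2ccc(O)cc2)c(C2CC(C)(C)Oc3c(CC=C(C)C)c(CCc4ccc(O)cc4)cc(O)c32)c(O)c2c1OC(C)(C)C=C2
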